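Assumption: read from the SMILES, the Cf ester is the (2R)-2-methylbutanoate and the C8 ester is the (Z)-2-methylbut-2-enoate (angelate). Ring atoms are Ca (CH bearing C7), Cb (CH2), Cc and Cd (oxirane carbons, methyl on Cd), Ce (CHOH) and Cf (CH–O-acyl); the side chain is C7 (=CH2), C8, C9, C10, C11.

## Structural features

The target has one carbocycle, ring A (Ca–Cf), with a cis-fused oxirane on Cc–Cd, a free hydroxyl on Ce, an (R)-2-methylbutanoate on Cf and a side chain on Ca. The side chain runs from C7, which carries an exocyclic methylene, through the angelate-bearing carbinol C8 and the methylene C9 to a 3,3-dimethyloxirane at C10/C11. Ca, Cf, Ce, Cd and Cc are five contiguous stereocentres, and the C7 branch, both ring oxygens and the oxirane oxygen all lie on one face. C8 and C10 are insulated from the ring and from each other by the sp2 carbon C7 and by C9, so neither can be set by relay from ring A. The fragile groups are the two trisubstituted oxiranes (acid), the angelate (Z to E isomerisation), the cis-vicinal hydroxy ester at Ce/Cf (acyl migration), the alpha centre of the 2-methylbutanoate and the allylic ester at C8. The real difficulty is the all-cis array combined with three differently dressed oxygens, and an end-game that must not need acid or base once the oxiranes are in place. The key step uses the fact that Cf–Ce–Cd–Cc, with oxygen on Cf and Ce and methyl on Cd, is a 1-alkoxy-2-silyloxy-3-methylbutadiene, while Ca–Cb with C7 as acyl carbon is a vinyl ketone. The cis relation of C7 and the Cf oxygen is the endo outcome of their cycloaddition.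

## Logic of the disconnections

26 to 25: the Cc–O and Cd–O bonds of the ring oxirane are cut. The oxirane must be cis to the Ce hydroxyl, and a free allylic hydroxyl can direct the oxidant. Two stereocentres then arise in the last step with no deprotection after it. The forward step must be syn-selective and must leave three other alkenes and the side-chain oxirane alone.

25 to 24: the Ce–H bond is cut back to a Ce ketone. As an enone the Cd=Cc bond is inert to electrophilic oxidants, and the Ce hydroxyl appears only after both esters are in place, so Ce never needs a protecting group. The reduction must be 1,2, from the face anti to the Cf acyloxy group, and without acyl migration.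

24 to 22 and 23, then 22 to 21: the Cf–O acyl bond and the benzylic ether bond are cut. The ether is needed as a donor in the key step and is exchanged at the ketone stage, where Cf–OH is the only hydroxyl. The forward steps need neutral oxidative deprotection and an esterification that neither racemises 23 nor epimerises Cf.

21 to 20: the C10–O and C11–O bonds are cut. In 20 the C10=C11 bond is the only electron-rich alkene, so C10 can be set by reagent control. The step must tolerate mildly basic buffer.

20 to 19: the Cd=Cc unsaturation is traced to the Ce=Cd silyl enol ether. The enol ether made by the key step is both a masked ketone and the regiochemical marker for dehydrogenation. Hydride loss must go toward Cc and not toward the methyl group.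

19 to 16 and 17: the C8–O acyl bond is cut. The acylation must not isomerise the Z acid.

16 to 15 to 14: the C8–H bond is cut through the ketone. The C7–C8 bond formation cannot be relied on to control C8, whereas a catalyst-controlled reduction of the alpha-methylene ketone can. This needs a mild oxidation and a reduction in which the C7 alkenyl group is the large substituent.

14 to 11 and 13 (13 from 12): the C7–C8 bond is cut. C7, the former acyl carbon of the dienophile, becomes an alkenyl nucleophile that adds to an aldehyde, giving the methylene group and the C8 oxygen in one convergent step. The alkenyl metal must tolerate a silyl enol ether and an enolisable aldehyde.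

11 to 9: the C7–O sulfonate bond is cut to the methyl ketone. Enolisation must be kinetic, at the methyl group, because an enolate at Ca would epimerise Ca or expel the Cf ether.

9 to 7 and 8: the Cf–Ca and Cb–Cc bonds are cut, which opens ring A to a diene and a vinyl ketone. One step then builds the ring, Ca and Cf, and leaves the Ce=Cd enol ether placed for the later oxidation. It demands ortho regiochemistry, endo selectivity and one enone face.

7 to 6, 6 to 3 and 4, 3 to 1 and 2: the O–Si bond, the acyl–isopropenyl C–C bond and the ether C–O bond are cut in turn. This reaches commercial materials in three steps. The enol ether must be Z, and the Grignard addition must stop at the ketone.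

Three points of design differ from the most obvious version of this plan:
- The silyl group is tert-butyldimethylsilyl, which should survive the acidic catalyst and five further steps yet is still removed oxidatively by Pd(OAc)2.
- The ring ketone stays masked as that enol ether while the methyl ketone is elaborated, because a borohydride reduction could not tell the two ketones apart.
- The Weinreb amide is made in one step from 1.

## Other disconnections considered

Alternative 1: the Ce–O and Cf–O bonds are traced to an arene. In the forward sense a whole-cell toluene dioxygenase adds dioxygen across one ring bond of 1-iodo-4-methylbenzene A1 to give the cis-dihydrodiol A2.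
- In favour: A2 has both carbinol centres in the absolute sense of Ce and Cf, the methyl group is on Cd, iodine at Ca is a coupling handle for C7, and Cd=Cc is ready for the directed epoxidation. No chiral catalyst or protecting group is needed.
- Against: Ca and Cb are sp2 in A2. One alkene of a conjugated diene would have to be saturated with hydrogen delivered anti to the Cf oxygen, whereas hydroxyl-directed hydrogenation delivers it syn and would put C7 trans. Such dienediols also dimerise and dehydrate to phenols easily, fermentation equipment is required, and the enantiopurity depends on how well the enzyme tells iodine from methyl.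
- Comparison: A2 is better than the chosen plan in steps to an oxygenated ring and in setting the Ce oxygen directly, where the chosen plan needs an oxidation and a reduction. The two are equal at Cf. The chosen cycloaddition is better at Ca, which it sets together with Cf and with Cb already saturated.

Alternative 2: the C7–O and C8–O bonds of an oxirane are cut, leading to the Z allylic alcohol A3, which a titanium–tartrate catalyst and an alkyl hydroperoxide would epoxidise to the epoxy alcohol A4. Converting the primary hydroxyl to a halide and opening reductively with Zn would then give C7=CH2 and the C8 hydroxyl.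
- In favour: C8 is set by a reagent with a reliable mnemonic, the methylene group arises in the same sequence, and the sensitive alpha-methylene ketone 15 is avoided. Only the allylic alcohol alkene should react.
- Against: the step does not build ring A and presupposes Ca, Ce and Cf. It needs a geometrically pure trisubstituted alkene on the hindered Ca. Z-substituted, branched allylic alcohols are the slow and less selective class for this epoxidation, and the Ca centre may be mismatched with the catalyst. The 2-methylbutanoate must also survive titanium alkoxides.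
- Comparison: on C8 control it is equal to the chosen plan (three reagent-controlled operations each) and better in avoiding 15. It is worse in convergence, because the C7–C8 bond and its geometry must be made earlier, and it offers nothing for the ring.

Alternative 3: the Ca–Cb and Ce–Cf bonds are cut. The silicon-tethered triene A5 would cyclise thermally to the cis-fused dioxasilolane ketone A6.
- In favour: the tether forces the Ce and Cf oxygens cis and the Z dienophile keeps C7 cis to the Cf oxygen, so three ring centres come from one step. Cd=Cc and the Ce oxygen are delivered at the right oxidation level, and C8 and most of the side chain are present from the start.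
- Against: the absolute sense of the ring depends on induction from C8 across a carbonyl, with no catalyst control. The beta-silyloxy enone is a deactivated dienophile, and the mixed bis-enol silaketal A5 is hydrolytically fragile and needs two enol geometries. The C7 ketone must later be methylenated beside two epimerisable centres, and the Ce/Cf diol must be differentiated after the tether is removed.
- Comparison: A6 is better than 9 in ring centres set per step and in redox economy at Ce, Cd and Cc. The two are equal in ring construction (one ring, two C–C bonds). The chosen plan is better in absolute stereocontrol and in the end-game.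

Key step: step 4

## Route

Step 1
Reactants: 1 2-chloro-N-methoxy-N-methylacetamide; 2 (4-methoxyphenyl)methanol
Product: 3 N-methoxy-2-[(4-methoxyphenyl)methoxy]-N-methylacetamide
Conditions: NaH, Bu4NI (cat.), THF, 0 °C to rt
Reagents that add atoms: none
Why: Williamson ether synthesis: the sodium alkoxide of 2 displaces the activated alpha-chloride of 1 by SN2, and the Weinreb amide resists alkoxide attack at the carbonyl; no stereocentre is formed.

Step 2
Reactants: 3 N-methoxy-2-[(4-methoxyphenyl)methoxy]-N-methylacetamide; 4 isopropenylmagnesium bromide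
Product: 6 1-[(4-methoxyphenyl)methoxy]-3-methylbut-3-en-2-one, via bromomagnesium hemiaminal chelate 5 (not isolated)
Conditions: 4 (1.3 equiv), THF, −78 to 0 °C; inverse quench into cold 1 M HCl
Reagents that add atoms: none
Why: Weinreb ketone synthesis: the chelate 5 does not collapse before work-up, so only one addition occurs; the cold acidic inverse quench protonates the released N,O-dimethylhydroxylamine before it can add to the new enone.

Step 3
Reactants: 6 1-[(4-methoxyphenyl)methoxy]-3-methylbut-3-en-2-one
Product: 7 tert-butyl({(1Z)-1-[(4-methoxyphenyl)methoxy]-3-methylbuta-1,3-dien-2-yl}oxy)dimethylsilane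
Conditions: t-BuMe2SiOTf, Et3N, CH2Cl2, −78 to 0 °C
Reagents that add atoms: tert-butyldimethylsilyl trifluoromethanesulfonate, CC(C)(C)[Si](C)(C)OS(=O)(=O)C(F)(F)F
Why: Soft enolisation (silyl triflate activation, amine deprotonation) is possible only at the CH2 between the carbonyl and the ether oxygen; the Z enol ether, with the ether oxygen syn to the silyloxy group and away from the isopropenyl group, avoids allylic 1,3-strain and should predominate, and any E isomer has its alkoxy group inside the s-cis diene and would be left behind in step 4.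

Step 4
Reactants: 7 tert-butyl({(1Z)-1-[(4-methoxyphenyl)methoxy]-3-methylbuta-1,3-dien-2-yl}oxy)dimethylsilane; 8 but-3-en-2-one
Product: 9 1-[(1R,2R)-3-{[tert-butyl(dimethyl)silyl]oxy}-2-[(4-methoxyphenyl)methoxy]-4-methylcyclohex-3-en-1-yl]ethan-1-one
Conditions: (S)-3,3-diphenyl-1-(2-methylphenyl)tetrahydro-1H,3H-pyrrolo[1,2-c][1,3,2]oxazaborole (20 mol %), (CF3SO2)2NH (18 mol %), 8 (2 equiv), CH2Cl2, −78 to −40 °C; Et3N quench
Reagents that add atoms: none
Why: The protonated oxazaborolidine binds the carbonyl oxygen of 8 in its s-trans form and lowers its LUMO, and 7 adds in a concerted, asynchronous [4+2] cycloaddition in which the Cb–Cc bond is the more advanced; the closest known reaction type is the oxazaborolidinium-catalysed Diels–Alder reaction of 2-silyloxy dienes with vinyl ketones and acrylates. Ring A is closed by an intermolecular cycloaddition, the two sigma bonds Cf–Ca and Cb–Cc forming suprafacially on both partners in a single event. Regiochemistry follows the diene HOMO: the 1-alkoxy and 3-methyl groups both enlarge the coefficient at the unsubstituted terminus Cc, which pairs with the large LUMO coefficient at the beta carbon Cb, and together they should outweigh the opposing 2-silyloxy group. Ca is set by the catalyst, which shields one face of the bound enone so that the diene meets the Si face at Ca (C7 > Cb > H); on the alpha-C–H···O binding model the catalyst from (S)-diphenylprolinol exposes the Si face of such an alpha carbon, so the (S) catalyst is specified. Cf is set relative to Ca by the endo transition state and the Z geometry of 7, whose alkoxy group lies outside the s-cis diene, so the acetyl group and the ether oxygen emerge cis. The step needs ortho regiochemistry, endo selectivity, one enone face and survival of the enol ether: acid catalysis sharpens the first two, the catalyst supplies the third, and the bulky silyl group, the low temperature and the amine quench guard against silyl transfer and a stepwise Mukaiyama–Michael path.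

Step 5
Reactants: 9 1-[(1R,2R)-3-{[tert-butyl(dimethyl)silyl]oxy}-2-[(4-methoxyphenyl)methoxy]-4-methylcyclohex-3-en-1-yl]ethan-1-one
Product: 11 1-[(1R,2R)-3-{[tert-butyl(dimethyl)silyl]oxy}-2-[(4-methoxyphenyl)methoxy]-4-methylcyclohex-3-en-1-yl]ethenyl trifluoromethanesulfonate, via potassium enolate 10 (not isolated)
Conditions: KN(SiMe3)2, THF, −78 °C; then PhN(SO2CF3)2, −78 to 0 °C
Reagents that add atoms: N-phenylbis(trifluoromethanesulfonimide), O=S(=O)(N(c1ccccc1)S(=O)(=O)C(F)(F)F)C(F)(F)F
Why: Kinetic deprotonation by the hindered amide occurs at the methyl group and not at the methine Ca, so Ca is not epimerised and no enolate forms that could expel the Cf ether; O-sulfonylation of 10 gives the terminal enol triflate.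

Step 6
Reactants: 12 4-methylpent-3-en-1-ol
Product: 13 4-methylpent-3-enal
Conditions: Dess–Martin periodinane, NaHCO3, CH2Cl2, 0 °C; used as a solution
Reagents that add atoms: none
Why: Dess–Martin oxidation under buffered, non-basic conditions stops at the aldehyde and should not move the beta,gamma-alkene into conjugation.

Step 7
Reactants: 11 1-[(1R,2R)-3-{[tert-butyl(dimethyl)silyl]oxy}-2-[(4-methoxyphenyl)methoxy]-4-methylcyclohex-3-en-1-yl]ethenyl trifluoromethanesulfonate; 13 4-methylpent-3-enal
Product: 14 (3RS)-2-[(1S,2R)-3-{[tert-butyl(dimethyl)silyl]oxy}-2-[(4-methoxyphenyl)methoxy]-4-methylcyclohex-3-en-1-yl]-6-methylhepta-1,5-dien-3-ol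
Conditions: CrCl2 (4 equiv), NiCl2 (2 mol %), DMF, rt
Reagents that add atoms: none
Why: Nozaki–Hiyama–Kishi coupling: nickel inserts into the C7–O bond of the triflate and transmetalation gives an alkenylchromium species that adds only to the aldehyde, leaving the silyl enol ether, the ether and the alkenes untouched; C8 forms without control and both epimers go on to step 8.

Step 8
Reactants: 14 (3RS)-2-[(1S,2R)-3-{[tert-butyl(dimethyl)silyl]oxy}-2-[(4-methoxyphenyl)methoxy]-4-methylcyclohex-3-en-1-yl]-6-methylhepta-1,5-dien-3-ol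
Product: 15 2-[(1S,2R)-3-{[tert-butyl(dimethyl)silyl]oxy}-2-[(4-methoxyphenyl)methoxy]-4-methylcyclohex-3-en-1-yl]-6-methylhepta-1,5-dien-3-one
Conditions: Dess–Martin periodinane, NaHCO3, CH2Cl2, 0 °C
Reagents that add atoms: none
Why: Dess–Martin oxidation of the allylic alcohol removes the uncontrolled C8 centre under buffered conditions that spare the silyl enol ether and should not isomerise the skipped C9 methylene.

Step 9
Reactants: 15 2-[(1S,2R)-3-{[tert-butyl(dimethyl)silyl]oxy}-2-[(4-methoxyphenyl)methoxy]-4-methylcyclohex-3-en-1-yl]-6-methylhepta-1,5-dien-3-one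
Product: 16 (3S)-2-[(1S,2R)-3-{[tert-butyl(dimethyl)silyl]oxy}-2-[(4-methoxyphenyl)methoxy]-4-methylcyclohex-3-en-1-yl]-6-methylhepta-1,5-dien-3-ol
Conditions: (R)-1-methyl-3,3-diphenyltetrahydro-1H,3H-pyrrolo[1,2-c][1,3,2]oxazaborole (0.5 equiv), catecholborane, toluene, −78 °C
Reagents that add atoms: none
Why: Corey–Bakshi–Shibata reduction: the ketone binds the catalyst boron anti to the larger, alpha-branched alkenyl group (C7) and hydride is delivered to the Re face of C8, which gives the S carbinol; catecholborane at low temperature reduces 1,2 and does not hydroborate the alkenes.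

Step 10
Reactants: 16 (3S)-2-[(1S,2R)-3-{[tert-butyl(dimethyl)silyl]oxy}-2-[(4-methoxyphenyl)methoxy]-4-methylcyclohex-3-en-1-yl]-6-methylhepta-1,5-dien-3-ol; 17 (2Z)-2-methylbut-2-enoic acid (angelic acid)
Product: 19 (3S)-2-[(1S,2R)-3-{[tert-butyl(dimethyl)silyl]oxy}-2-[(4-methoxyphenyl)methoxy]-4-methylcyclohex-3-en-1-yl]-6-methylhepta-1,5-dien-3-yl (2Z)-2-methylbut-2-enoate, via angelic 2,4,6-trichlorobenzoic anhydride 18 (not isolated)
Conditions: 17, 2,4,6-Cl3C6H2COCl, Et3N, toluene, rt; then 16, 75 °C
Reagents that add atoms: none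
Why: Yamaguchi esterification: the shielded aroyl carbonyl of 18 sends the alcohol to the angeloyl carbonyl, and leaving out nucleophilic catalysts avoids the addition–elimination that converts the Z acid into its E isomer; C8 is not touched.

Step 11
Reactants: 19 (3S)-2-[(1S,2R)-3-{[tert-butyl(dimethyl)silyl]oxy}-2-[(4-methoxyphenyl)methoxy]-4-methylcyclohex-3-en-1-yl]-6-methylhepta-1,5-dien-3-yl (2Z)-2-methylbut-2-enoate
Product: 20 (3S)-2-[(1S,2R)-2-[(4-methoxyphenyl)methoxy]-4-methyl-3-oxocyclohex-4-en-1-yl]-6-methylhepta-1,5-dien-3-yl (2Z)-2-methylbut-2-enoate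
Conditions: Pd(OAc)2 (1.2 equiv), MeCN, rt to 40 °C
Reagents that add atoms: none
Why: Saegusa–Ito oxidation: divalent palladium displaces silicon to give a palladium enolate bound at Cd, and syn beta-hydride elimination toward the ring methylene Cc gives the conjugated endocyclic enone on the side fixed by the cycloaddition; no stereocentre is involved.

Step 12
Reactants: 20 (3S)-2-[(1S,2R)-2-[(4-methoxyphenyl)methoxy]-4-methyl-3-oxocyclohex-4-en-1-yl]-6-methylhepta-1,5-dien-3-yl (2Z)-2-methylbut-2-enoate
Product: 21 (2S)-1-[(2R)-3,3-dimethyloxiran-2-yl]-3-[(1S,2R)-2-[(4-methoxyphenyl)methoxy]-4-methyl-3-oxocyclohex-4-en-1-yl]but-3-en-2-yl (2Z)-2-methylbut-2-enoate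
Conditions: 1,2:4,5-di-O-isopropylidene-β-D-erythro-2,3-hexodiulo-2,6-pyranose (0.3 equiv), KHSO5 (as 2KHSO5·KHSO4·K2SO4), K2CO3, Bu4NHSO4, MeCN–CH2(OMe)2/aq. Na2B4O7 buffer (pH 10.5), 0 °C
Reagents that add atoms: potassium peroxymonosulfate, [K+].[O-]S(=O)(=O)OO
Why: Shi epoxidation: the chiral dioxirane formed in the flask transfers oxygen through a spiro transition state to the only electron-rich alkene, C10=C11, while the enone, the enoate and the ester-flanked methylene are electron-poor; the D-fructose-derived ketone gives the R configuration at C10 by reagent control.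

Step 13
Reactants: 21 (2S)-1-[(2R)-3,3-dimethyloxiran-2-yl]-3-[(1S,2R)-2-[(4-methoxyphenyl)methoxy]-4-methyl-3-oxocyclohex-4-en-1-yl]but-3-en-2-yl (2Z)-2-methylbut-2-enoate
Product: 22 (2S)-1-[(2R)-3,3-dimethyloxiran-2-yl]-3-[(1S,2R)-2-hydroxy-4-methyl-3-oxocyclohex-4-en-1-yl]but-3-en-2-yl (2Z)-2-methylbut-2-enoate
Conditions: DDQ, CH2Cl2–pH 7 phosphate buffer, 0 °C to rt
Reagents that add atoms: none
Why: Oxidative cleavage of the 4-methoxybenzyl ether by hydride abstraction and hydrolysis of the resulting oxocarbenium ion; the buffer keeps the medium neutral for the oxirane and no stereocentre is involved.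

Step 14
Reactants: 22 (2S)-1-[(2R)-3,3-dimethyloxiran-2-yl]-3-[(1S,2R)-2-hydroxy-4-methyl-3-oxocyclohex-4-en-1-yl]but-3-en-2-yl (2Z)-2-methylbut-2-enoate; 23 (2R)-2-methylbutanoic acid
Product: 24 (2S)-1-[(2R)-3,3-dimethyloxiran-2-yl]-3-[(1S,2R)-4-methyl-2-{[(2R)-2-methylbutanoyl]oxy}-3-oxocyclohex-4-en-1-yl]but-3-en-2-yl (2Z)-2-methylbut-2-enoate
Conditions: EDC·HCl, 4-(dimethylamino)pyridine (cat.), CH2Cl2, 0 °C to rt
Reagents that add atoms: none
Why: Steglich esterification of the only hydroxyl; carbodiimide activation with a catalytic acyl-transfer base at low temperature is mild enough to keep the alpha centre of 23 and the enolisable Cf centre intact.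

Step 15
Reactants: 24 (2S)-1-[(2R)-3,3-dimethyloxiran-2-yl]-3-[(1S,2R)-4-methyl-2-{[(2R)-2-methylbutanoyl]oxy}-3-oxocyclohex-4-en-1-yl]but-3-en-2-yl (2Z)-2-methylbut-2-enoate
Product: 25 (2S)-1-[(2R)-3,3-dimethyloxiran-2-yl]-3-[(1S,5S,6R)-5-hydroxy-4-methyl-6-{[(2R)-2-methylbutanoyl]oxy}cyclohex-3-en-1-yl]but-3-en-2-yl (2Z)-2-methylbut-2-enoate
Conditions: NaBH4, CeCl3·7H2O, MeOH, −78 °C; AcOH quench
Reagents that add atoms: none
Why: Luche reduction: cerium-assisted 1,2-hydride addition to the enone; with the large C7 chain equatorial the Cf acyloxy group is axial and hydride adds axially, anti to it, so the new Ce hydroxyl is cis to both neighbours; the low temperature and the acidic quench are chosen to suppress acyl migration.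

Step 16
Reactants: 25 (2S)-1-[(2R)-3,3-dimethyloxiran-2-yl]-3-[(1S,5S,6R)-5-hydroxy-4-methyl-6-{[(2R)-2-methylbutanoyl]oxy}cyclohex-3-en-1-yl]but-3-en-2-yl (2Z)-2-methylbut-2-enoate
Product: 26 (2S)-1-[(2R)-3,3-dimethyloxiran-2-yl]-3-[(1S,3S,4R,5R,6R)-5-hydroxy-6-methyl-4-{[(2R)-2-methylbutanoyl]oxy}-7-oxabicyclo[4.1.0]heptan-3-yl]but-3-en-2-yl (2Z)-2-methylbut-2-enoate
Conditions: VO(acac)2 (5 mol %), t-BuOOH, CH2Cl2, 0 °C to rt
Reagents that add atoms: tert-butyl hydroperoxide, CC(C)(C)OO
Why: Hydroxyl-directed vanadium-catalysed epoxidation: the Ce alkoxide binds vanadium and the peroxide oxygen is delivered to the adjacent Cd=Cc bond on the hydroxyl face, setting Cc and Cd cis to the Ce oxygen; the other alkenes are not allylic to a free hydroxyl and the neutral medium spares both oxiranes and both esters.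

## Compound list

1 | 2-chloro-N-methoxy-N-methylacetamide | CON(C)C(=O)CCl | starting material
2 | (4-methoxyphenyl)methanol | COc1ccc(CO)cc1 | starting material
3 | N-methoxy-2-[(4-methoxyphenyl)methoxy]-N-methylacetamide | CON(C)C(=O)COCc1ccc(OC)cc1 | intermediate
4 | isopropenylmagnesium bromide | CC(=C)[Mg]Br | starting material
5 | bromomagnesium hemiaminal chelate of 3 and 4 | C=C(C)C(O[Mg]Br)(COCc1ccc(OC)cc1)N(C)OC | intermediate (not isolated)
6 | 1-[(4-methoxyphenyl)methoxy]-3-methylbut-3-en-2-one | C=C(C)C(=O)COCc1ccc(OC)cc1 | intermediate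
7 | tert-butyl({(1Z)-1-[(4-methoxyphenyl)methoxy]-3-methylbuta-1,3-dien-2-yl}oxy)dimethylsilane | C=C(C)/C(O[Si](C)(C)C(C)(C)C)=C/OCc1ccc(OC)cc1 | intermediate
8 | but-3-en-2-one | CC(=O)C=C | starting material
9 | 1-[(1R,2R)-3-{[tert-butyl(dimethyl)silyl]oxy}-2-[(4-methoxyphenyl)methoxy]-4-methylcyclohex-3-en-1-yl]ethan-1-one | CC(=O)[C@@H]1CCC(C)=C(O[Si](C)(C)C(C)(C)C)[C@@H]1OCc1ccc(OC)cc1 | intermediate
10 | potassium 1-[(1R,2R)-3-{[tert-butyl(dimethyl)silyl]oxy}-2-[(4-methoxyphenyl)methoxy]-4-methylcyclohex-3-en-1-yl]ethen-1-olate | C=C(O[K])[C@@H]1CCC(C)=C(O[Si](C)(C)C(C)(C)C)[C@@H]1OCc1ccc(OC)cc1 | intermediate (not isolated)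
11 | 1-[(1R,2R)-3-{[tert-butyl(dimethyl)silyl]oxy}-2-[(4-methoxyphenyl)methoxy]-4-methylcyclohex-3-en-1-yl]ethenyl trifluoromethanesulfonate | C=C(OS(=O)(=O)C(F)(F)F)[C@@H]1CCC(C)=C(O[Si](C)(C)C(C)(C)C)[C@@H]1OCc1ccc(OC)cc1 | intermediate
12 | 4-methylpent-3-en-1-ol | CC(C)=CCCO | starting material
13 | 4-methylpent-3-enal | CC(C)=CCC=O | intermediate
14 | (3RS)-2-[(1S,2R)-3-{[tert-butyl(dimethyl)silyl]oxy}-2-[(4-methoxyphenyl)methoxy]-4-methylcyclohex-3-en-1-yl]-6-methylhepta-1,5-dien-3-ol | C=C(C(O)CC=C(C)C)[C@@H]1CCC(C)=C(O[Si](C)(C)C(C)(C)C)[C@@H]1OCc1ccc(OC)cc1 | intermediate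
15 | 2-[(1S,2R)-3-{[tert-butyl(dimethyl)silyl]oxy}-2-[(4-methoxyphenyl)methoxy]-4-methylcyclohex-3-en-1-yl]-6-methylhepta-1,5-dien-3-one | C=C(C(=O)CC=C(C)C)[C@@H]1CCC(C)=C(O[Si](C)(C)C(C)(C)C)[C@@H]1OCc1ccc(OC)cc1 | intermediate
16 | (3S)-2-[(1S,2R)-3-{[tert-butyl(dimethyl)silyl]oxy}-2-[(4-methoxyphenyl)methoxy]-4-methylcyclohex-3-en-1-yl]-6-methylhepta-1,5-dien-3-ol | C=C([C@H](CC=C(C)C)O)[C@@H]1CCC(C)=C(O[Si](C)(C)C(C)(C)C)[C@@H]1OCc1ccc(OC)cc1 | intermediate
17 | (2Z)-2-methylbut-2-enoic acid (angelic acid) | C/C=C(/C)C(=O)O | starting material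
18 | (2Z)-2-methylbut-2-enoic 2,4,6-trichlorobenzoic anhydride | C/C=C(/C)C(=O)OC(=O)c1c(Cl)cc(Cl)cc1Cl | intermediate (not isolated)
19 | (3S)-2-[(1S,2R)-3-{[tert-butyl(dimethyl)silyl]oxy}-2-[(4-methoxyphenyl)methoxy]-4-methylcyclohex-3-en-1-yl]-6-methylhepta-1,5-dien-3-yl (2Z)-2-methylbut-2-enoate | C=C([C@H](CC=C(C)C)OC(=O)/C(C)=C\C)[C@@H]1CCC(C)=C(O[Si](C)(C)C(C)(C)C)[C@@H]1OCc1ccc(OC)cc1 | intermediate
20 | (3S)-2-[(1S,2R)-2-[(4-methoxyphenyl)methoxy]-4-methyl-3-oxocyclohex-4-en-1-yl]-6-methylhepta-1,5-dien-3-yl (2Z)-2-methylbut-2-enoate | C=C([C@H](CC=C(C)C)OC(=O)/C(C)=C\C)[C@@H]1CC=C(C)C(=O)[C@@H]1OCc1ccc(OC)cc1 | intermediate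
21 | (2S)-1-[(2R)-3,3-dimethyloxiran-2-yl]-3-[(1S,2R)-2-[(4-methoxyphenyl)methoxy]-4-methyl-3-oxocyclohex-4-en-1-yl]but-3-en-2-yl (2Z)-2-methylbut-2-enoate | C=C([C@H](C[C@H]1OC1(C)C)OC(=O)/C(C)=C\C)[C@@H]1CC=C(C)C(=O)[C@@H]1OCc1ccc(OC)cc1 | intermediate
22 | (2S)-1-[(2R)-3,3-dimethyloxiran-2-yl]-3-[(1S,2R)-2-hydroxy-4-methyl-3-oxocyclohex-4-en-1-yl]but-3-en-2-yl (2Z)-2-methylbut-2-enoate | C=C([C@H](C[C@H]1OC1(C)C)OC(=O)/C(C)=C\C)[C@@H]1CC=C(C)C(=O)[C@@H]1O | intermediate
23 | (2R)-2-methylbutanoic acid | CC[C@@H](C)C(=O)O | starting material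
24 | (2S)-1-[(2R)-3,3-dimethyloxiran-2-yl]-3-[(1S,2R)-4-methyl-2-{[(2R)-2-methylbutanoyl]oxy}-3-oxocyclohex-4-en-1-yl]but-3-en-2-yl (2Z)-2-methylbut-2-enoate | C=C([C@H](C[C@H]1OC1(C)C)OC(=O)/C(C)=C\C)[C@@H]1CC=C(C)C(=O)[C@@H]1OC(=O)[C@H](C)CC | intermediate
25 | (2S)-1-[(2R)-3,3-dimethyloxiran-2-yl]-3-[(1S,5S,6R)-5-hydroxy-4-methyl-6-{[(2R)-2-methylbutanoyl]oxy}cyclohex-3-en-1-yl]but-3-en-2-yl (2Z)-2-methylbut-2-enoate | C=C([C@H](C[C@H]1OC1(C)C)OC(=O)/C(C)=C\C)[C@@H]1CC=C(C)[C@H](O)[C@@H]1OC(=O)[C@H](C)CC | intermediate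
26 | (2S)-1-[(2R)-3,3-dimethyloxiran-2-yl]-3-[(1S,3S,4R,5R,6R)-5-hydroxy-6-methyl-4-{[(2R)-2-methylbutanoyl]oxy}-7-oxabicyclo[4.1.0]heptan-3-yl]but-3-en-2-yl (2Z)-2-methylbut-2-enoate | C=C([C@H](C[C@H]1OC1(C)C)OC(=O)/C(C)=C\C)[C@@H]1C[C@@H]2O[C@]2(C)[C@H](O)[C@@H]1OC(=O)[C@H](C)CC | target

## Step count and least certain steps

Total: 16 steps. Longest linear sequence: 15 steps (steps 1 to 5 and 7 to 16); step 6 is a one-step side branch.

Step 4 (key step). The most likely failure is acid-promoted silyl transfer from the diene to the catalyst-bound enone, which would give a Mukaiyama–Michael adduct without ring closure. Loss of regio- or enantiocontrol is also possible, because the ether oxygen competes for boron and this 1,2-dioxygenated diene has no direct precedent. The sense of induction is assigned from the binding model and would have to be confirmed on the first adduct. The fallback sets out from 7 and 8 and gives up catalyst control. The two are heated without acid (toluene, 80 °C, a trace of Et3N) to give the racemic cis adduct F1 by the thermal endo cycloaddition. Steps 5, 7 and 8 are then run on racemic material to give the racemic enol triflate F2, the racemic alcohol mixture F3 and the racemic enone F4. The reagent-controlled reduction of step 9 should convert F4 into two diastereomeric (8S) alcohols, 16 and its ring-enantiomeric diastereomer F5, which are separated by chromatography. The route is rejoined at 16, at the cost of half the material.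

Step 11. Palladation of the hindered, tetrasubstituted silyl enol ether may be slow. The zerovalent palladium that builds up could then ionise the allylic angelate, or beta-hydride loss could go toward the methyl group. The fallback sets out from 19. Regiospecific selenenylation of the silyl enol ether with PhSeCl (CH2Cl2, −78 °C) gives the alpha-phenylselanyl ketone F6 as a mixture at Cd. Oxidation with H2O2 and pyridine at 0 °C, followed by syn elimination of the selenoxide toward the ring methylene, returns the route at 20.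

Step 15. The new Ce alkoxide is cis-vicinal to the Cf ester, so 1,2-acyl migration during the borohydride reduction is the main danger, with hydride delivery from the wrong face a lesser one. The fallback sets out from 21 and reduces before the ester exchange. Luche reduction of 21 gives the allylic alcohol F7, and Et3SiCl with imidazole gives the silyl ether F8. DDQ in buffered CH2Cl2 then frees the Cf hydroxyl in F9, and esterification with 23 (EDC·HCl, 4-(dimethylamino)pyridine) gives F10. Removal of the silyl group with HF·pyridine buffered with pyridine (THF, 0 °C) returns the route at 25, two steps longer.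

Step 7. The beta,gamma-unsaturated aldehyde 13 may enolise or isomerise on Lewis-acidic chromium while nickel inserts only slowly into the hindered triflate, giving low conversion. The fallback sets out from 9 and avoids both 11 and chromium. Condensation with 2,4,6-triisopropylbenzenesulfonohydrazide gives the hydrazone F11. n-BuLi (2.2 equiv, THF, −78 to 0 °C) converts it by the Shapiro reaction into the alkenyllithium F12, and addition of 13 at −78 °C returns the route at 14.

Step 10. At 75 °C the angeloyl unit may isomerise to the E (tigloyl) form during acyl transfer. The fallback sets out from 16 and builds the Z alkene instead of transferring it. Esterification with 2-[bis(2,2,2-trifluoroethoxy)phosphoryl]propanoic acid (EDC·HCl, 4-(dimethylamino)pyridine) gives the phosphonate ester F13. Still–Gennari olefination with acetaldehyde (KN(SiMe3)2, 18-crown-6, THF, −78 °C) gives the Z enoate and returns the route at 19.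

## Further compounds

F1 | step 4 | racemic 1-[(1R,2R)-3-{[tert-butyl(dimethyl)silyl]oxy}-2-[(4-methoxyphenyl)methoxy]-4-methylcyclohex-3-en-1-yl]ethan-1-one | CC(=O)[C@@H]1CCC(C)=C(O[Si](C)(C)C(C)(C)C)[C@@H]1OCc1ccc(OC)cc1.CC(=O)[C@H]1CCC(C)=C(O[Si](C)(C)C(C)(C)C)[C@H]1OCc1ccc(OC)cc1
F2 | step 4 | racemic 1-[(1R,2R)-3-{[tert-butyl(dimethyl)silyl]oxy}-2-[(4-methoxyphenyl)methoxy]-4-methylcyclohex-3-en-1-yl]ethenyl trifluoromethanesulfonate | C=C(OS(=O)(=O)C(F)(F)F)[C@@H]1CCC(C)=C(O[Si](C)(C)C(C)(C)C)[C@@H]1OCc1ccc(OC)cc1.C=C(OS(=O)(=O)C(F)(F)F)[C@H]1CCC(C)=C(O[Si](C)(C)C(C)(C)C)[C@H]1OCc1ccc(OC)cc1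
F3 | step 4 | racemic 2-[(1S,2R)-3-{[tert-butyl(dimethyl)silyl]oxy}-2-[(4-methoxyphenyl)methoxy]-4-methylcyclohex-3-en-1-yl]-6-methylhepta-1,5-dien-3-ol, both C3 epimers | C=C(C(O)CC=C(C)C)[C@@H]1CCC(C)=C(O[Si](C)(C)C(C)(C)C)[C@@H]1OCc1ccc(OC)cc1.C=C(C(O)CC=C(C)C)[C@H]1CCC(C)=C(O[Si](C)(C)C(C)(C)C)[C@H]1OCc1ccc(OC)cc1
F4 | step 4 | racemic 2-[(1S,2R)-3-{[tert-butyl(dimethyl)silyl]oxy}-2-[(4-methoxyphenyl)methoxy]-4-methylcyclohex-3-en-1-yl]-6-methylhepta-1,5-dien-3-one | C=C(C(=O)CC=C(C)C)[C@@H]1CCC(C)=C(O[Si](C)(C)C(C)(C)C)[C@@H]1OCc1ccc(OC)cc1.C=C(C(=O)CC=C(C)C)[C@H]1CCC(C)=C(O[Si](C)(C)C(C)(C)C)[C@H]1OCc1ccc(OC)cc1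
F5 | step 4 | (3S)-2-[(1R,2S)-3-{[tert-butyl(dimethyl)silyl]oxy}-2-[(4-methoxyphenyl)methoxy]-4-methylcyclohex-3-en-1-yl]-6-methylhepta-1,5-dien-3-ol | C=C([C@H](CC=C(C)C)O)[C@H]1CCC(C)=C(O[Si](C)(C)C(C)(C)C)[C@H]1OCc1ccc(OC)cc1
F6 | step 11 | (3S)-2-[(1S,2R)-2-[(4-methoxyphenyl)methoxy]-4-methyl-3-oxo-4-(phenylselanyl)cyclohexyl]-6-methylhepta-1,5-dien-3-yl (2Z)-2-methylbut-2-enoate, both epimers at the selenium-bearing carbon | C=C([C@H](CC=C(C)C)OC(=O)/C(C)=C\C)[C@@H]1CCC(C)([Se]c2ccccc2)C(=O)[C@@H]1OCc1ccc(OC)cc1
F7 | step 15 | (2S)-1-[(2R)-3,3-dimethyloxiran-2-yl]-3-[(1S,5S,6R)-5-hydroxy-6-[(4-methoxyphenyl)methoxy]-4-methylcyclohex-3-en-1-yl]but-3-en-2-yl (2Z)-2-methylbut-2-enoate | C=C([C@H](C[C@H]1OC1(C)C)OC(=O)/C(C)=C\C)[C@@H]1CC=C(C)[C@H](O)[C@@H]1OCc1ccc(OC)cc1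
F8 | step 15 | (2S)-1-[(2R)-3,3-dimethyloxiran-2-yl]-3-[(1S,5S,6R)-6-[(4-methoxyphenyl)methoxy]-4-methyl-5-[(triethylsilyl)oxy]cyclohex-3-en-1-yl]but-3-en-2-yl (2Z)-2-methylbut-2-enoate | C=C([C@H](C[C@H]1OC1(C)C)OC(=O)/C(C)=C\C)[C@@H]1CC=C(C)[C@H](O[Si](CC)(CC)CC)[C@@H]1OCc1ccc(OC)cc1
F9 | step 15 | (2S)-1-[(2R)-3,3-dimethyloxiran-2-yl]-3-[(1S,5S,6R)-6-hydroxy-4-methyl-5-[(triethylsilyl)oxy]cyclohex-3-en-1-yl]but-3-en-2-yl (2Z)-2-methylbut-2-enoate | C=C([C@H](C[C@H]1OC1(C)C)OC(=O)/C(C)=C\C)[C@@H]1CC=C(C)[C@H](O[Si](CC)(CC)CC)[C@@H]1O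
F10 | step 15 | (2S)-1-[(2R)-3,3-dimethyloxiran-2-yl]-3-[(1S,5S,6R)-4-methyl-6-{[(2R)-2-methylbutanoyl]oxy}-5-[(triethylsilyl)oxy]cyclohex-3-en-1-yl]but-3-en-2-yl (2Z)-2-methylbut-2-enoate | C=C([C@H](C[C@H]1OC1(C)C)OC(=O)/C(C)=C\C)[C@@H]1CC=C(C)[C@H](O[Si](CC)(CC)CC)[C@@H]1OC(=O)[C@H](C)CC
F11 | step 7 | N'-{1-[(1S,2R)-3-{[tert-butyl(dimethyl)silyl]oxy}-2-[(4-methoxyphenyl)methoxy]-4-methylcyclohex-3-en-1-yl]ethylidene}-2,4,6-tri(propan-2-yl)benzenesulfonohydrazide | CC(=NNS(=O)(=O)c1c(C(C)C)cc(C(C)C)cc1C(C)C)[C@@H]1CCC(C)=C(O[Si](C)(C)C(C)(C)C)[C@@H]1OCc1ccc(OC)cc1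
F12 | step 7 | {1-[(1S,2R)-3-{[tert-butyl(dimethyl)silyl]oxy}-2-[(4-methoxyphenyl)methoxy]-4-methylcyclohex-3-en-1-yl]ethenyl}lithium | [Li]C(=C)[C@@H]1CCC(C)=C(O[Si](C)(C)C(C)(C)C)[C@@H]1OCc1ccc(OC)cc1
F13 | step 10 | (3S)-2-[(1S,2R)-3-{[tert-butyl(dimethyl)silyl]oxy}-2-[(4-methoxyphenyl)methoxy]-4-methylcyclohex-3-en-1-yl]-6-methylhepta-1,5-dien-3-yl 2-[bis(2,2,2-trifluoroethoxy)phosphoryl]propanoate | C=C([C@H](CC=C(C)C)OC(=O)C(C)P(=O)(OCC(F)(F)F)OCC(F)(F)F)[C@@H]1CCC(C)=C(O[Si](C)(C)C(C)(C)C)[C@@H]1OCc1ccc(OC)cc1
A1 | alternative 1 | 1-iodo-4-methylbenzene | Cc1ccc(I)cc1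
A2 | alternative 1 | (1S,2S)-3-iodo-6-methylcyclohexa-3,5-diene-1,2-diol | IC1=CC=C(C)[C@H](O)[C@@H]1O
A3 | alternative 2 | (1R,2S,6S)-6-[(2Z)-1-hydroxy-6-methylhepta-2,5-dien-2-yl]-3-methyl-2-[(triethylsilyl)oxy]cyclohex-3-en-1-yl (2R)-2-methylbutanoate | OC/C(=C\CC=C(C)C)[C@@H]1CC=C(C)[C@H](O[Si](CC)(CC)CC)[C@@H]1OC(=O)[C@H](C)CC
A4 | alternative 2 | (1R,2S,6R)-6-[(2R,3S)-2-(hydroxymethyl)-3-(3-methylbut-2-en-1-yl)oxiran-2-yl]-3-methyl-2-[(triethylsilyl)oxy]cyclohex-3-en-1-yl (2R)-2-methylbutanoate | OC[C@]1(O[C@H]1CC=C(C)C)[C@@H]2CC=C(C)[C@H](O[Si](CC)(CC)CC)[C@@H]2OC(=O)[C@H](C)CC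
A5 | alternative 3 | (1Z,4S)-4-[(4-methoxyphenyl)methoxy]-7-methyl-1-{[{[(1E)-2-methylbuta-1,3-dien-1-yl]oxy}di(propan-2-yl)silyl]oxy}octa-1,6-dien-3-one | C=C/C(C)=C/O[Si](C(C)C)(C(C)C)O/C=C\C(=O)[C@H](CC=C(C)C)OCc1ccc(OC)cc1
A6 | alternative 3 | (2S)-2-[(4-methoxyphenyl)methoxy]-5-methyl-1-[(3aR,4R,7aS)-7-methyl-2,2-di(propan-2-yl)-3a,4,5,7a-tetrahydro-1,3,2-benzodioxasilol-4-yl]hex-4-en-1-one | O=C([C@H](CC=C(C)C)OCc3ccc(OC)cc3)[C@@H]1CC=C(C)[C@@H]2O[Si](C(C)C)(C(C)C)O[C@H]12
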